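All constants were set for the occasion; the result is computed.

The product Z.L forms when Z catches dissolved L. That L comes into solution from the gas G, held at constant pressure, and Z.L then passes on to E.

    Z.L ⇌ E (K1 = 2.82, k1 = 0.213 s⁻¹)
    G ⇌ L, rate k2*(csat - [L]) (k2 = 0.422 s⁻¹, csat = 0.047 mM)
    Z + L ⇌ Z.L (K3 = 16000 L mol⁻¹, k3 = 1.27 × 10⁵ L mol⁻¹ s⁻¹)

Z 0.50 mM; G 0.047 mM (held); time 10 s

- at the start none of L is dissolved
- run time (flask): 10 s

* the Z.L standing at 10 s, as a percentage of the Z charged
* the change that raises the amount of Z.L at 10 s, in percent of the Z charged most ("none" if none brings more than 2 percentage points) (dusk / dawn / none)
* amount of Z.L at 10 s, in percent of the Z charged, after dusk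

- dusk: doubling the transfer coefficient of step 2, all else as stated
- dawn: doubling the saturation concentration of G, all else as stated

We ask first where the flask must end. At rest L stands at saturation, so Z.L over Z equals the binding constant times the saturation concentration, and E over Z.L equals the constant of the last step. That puts 19.4% of the charge in Z.L and takes 74.2% out of free Z, and these proportions contain no amount of Z.

The approach to that end depends on the feed. Capture of L, taken by its forward rate with Z as charged, has a half-life of 0.011 s, far shorter than the 1.64 s of transfer, so at the start transfer is the rate-limiting step. We therefore carry the value 39.7%, the feed share: transfer coefficient times saturation concentration times time, over the Z charged.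

The neighbour with 0.85 mM of Z looks nearly the same, but its feed share is 23.3%, lower than the flask's, since the same gas is spread over more Z. Both shares fall short of the 74.2% the end requires, so we expect each flask to stand where its feed has brought it, the neighbour lower in percent.

For the flask, a steady feed into Z.L, with Z.L relaxing towards E at 0.289 s⁻¹, leaves 50.3% of the feed as Z.L, which gives 20.0%. This rough reckoning puts L at about 44.0% of saturation at the asked time, and we take the mean driving force as lower by 22.0%, so we commit to 15.6%. Dusk and dawn each double the feed share, but dusk leaves the end at 19.4% while dawn lifts it to 22.3%. We choose dawn and give no figure for dusk, since the doubled feed share times the same split comes to 40.0%, above the end of 19.4%.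

The forecast gave 15%, slightly under ours, with 22.4% after dusk and dawn as best, since “raising the saturation concentration keeps the driving force larger as L builds up”.

The flask gives 14.9% of Z.L, 22.1% after dusk, and dawn as the best change, with a gain of 12 percentage points against 7.3 points for dusk. At 10.0 s the flask has 70% of its Z left, so 30.4% of the charge is bound against a feed share of 39.7%. The neighbour with 0.85 mM of Z has a feed share of 23.3%, and with 80% of its Z left at 10.0 s it has 20.0% bound, of which Z.L holds 9.97%.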